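**Retrosynthetic overview**
1. Target 27 comes from fourfold alcohol oxidation of tetraol 25. Compound 25 comes from a 1,3-allylic transposition of adduct 23, which is made by 1,2-addition of the right-half Grignard 21 to the left-half enone 20 (C9′–C12′ bond).
2. Left half: ring B is made first and ring A last. In the key step Cp2TiCl cleaves a trisubstituted epoxide homolytically, and the tertiary C4′ radical closes ring A by 6-exo attack on the terminal carbon of a 6,6-disubstituted cyclohexa-2,4-dienone (C4′–C5′ bond).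
3. Right half: the cyclohexane comes first, then the oxepane by 7-endo opening of the same kind of epoxide by O7. C10 is set by hydrogenation. C11 and the C12–C12′ bond are set by radical chloromethylation of an exocyclic methylene.
4. Both halves are the two enantiomers of one racemic cyclohexenone 8, made by epoxy-ketone reductive alkylation. They are told apart by reagent-controlled epoxidation followed by lipase hydrolysis.
5. Carbon count: 2 × (2-methylcyclohexenone + 5-iodo-2-methylpent-2-ene + MeI) plus two C1 reagents gives C30.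

Assumption and locants (one line): 1 and 4 are catalogue compounds; right half C2 (CMe2–O), C3 (oxepanone C=O), C6 (quaternary C), C7 (CH–O), C10 (CH–CH3), C11 (CH carrying the tether), C12 (tether CH2); left half primed, C3′ (ring A C=O), C4′ (CMe2), C5′=C6′(OH), C7′ (C=O), C8′(CH3)=C9′, C10′ (quaternary C), C12′ (tether CH2); centres that are erased later are drawn only where one isomer is expected.

**Step 1**
Reactants: 1 2-methylcyclohex-2-en-1-one
Product: 2 (±)-2,6-dimethylcyclohex-2-en-1-one
Conditions: LiN(iPr)2, THF, −78 °C; MeI, −78 → 0 °C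
Reagents that add atoms: iodomethane CI
Why: Kinetic deprotonation of a cyclohexenone occurs at the alpha-prime carbon, so this enolate alkylation installs the methyl group that becomes C10–CH3 in one half and C8′–CH3 in the other; the new centre is erased in step 4.

**Step 2**
Reactants: 2 (±)-2,6-dimethylcyclohex-2-en-1-one
Product: 3 (±)-(1R*,6R*)-1,3-dimethyl-7-oxabicyclo[4.1.0]heptan-2-one (C3 epimers)
Conditions: 30% H2O2, NaOH (0.3 equiv), MeOH, 0 °C
Reagents that add atoms: hydrogen peroxide OO
Why: Weitz–Scheffer nucleophilic epoxidation attacks the electron-poor enone alkene and places the oxygen that becomes O7 (or the C5′ leaving group) next to the methyl-bearing carbon.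

**Step 3**
Reactants: 3 (±)-epoxy ketone; 4 5-iodo-2-methylpent-2-ene
Product: 7 (±)-(1R*,2S*)-2,4-dimethyl-2-(4-methylpent-3-en-1-yl)-3-oxocyclohexyl acetate (C4 epimers), via dilithium oxido enolate 5 (not isolated), via lithium alkoxide 6 (not isolated)
Conditions: Li (2.2 equiv), NH3(l)–THF, −78 °C; 4, −78 → −33 °C; evaporate NH3; Ac2O, THF, 0 °C
Reagents that add atoms: acetic anhydride CC(=O)OC(C)=O
Why: Dissolving-metal cleavage of the C(alpha)–O bond of an alpha,beta-epoxy ketone gives the regiodefined beta-oxido enolate (reductive alkylation), which is alkylated on the face opposite the neighbouring lithium alkoxide so that the chain is trans to oxygen at the new quaternary carbon, and the alkoxide is then O-acylated in the same flask.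

**Step 4**
Reactants: 7 (±)-keto acetate
Product: 8 (±)-(1R*,2S*)-2,4-dimethyl-2-(4-methylpent-3-en-1-yl)-3-oxocyclohex-4-en-1-yl acetate
Conditions: IBX (2.5 equiv), DMSO–PhF, 75 °C
Reagents that add atoms: none
Why: IBX dehydrogenation of a ketone proceeds through its enol, only one alpha-CH is available, the acetate and the isolated alkene are inert, and the epimeric methyl centre is removed.

**Step 5**
Reactants: 8 (±)-enone acetate
Product: 9 (1R,2S)-2-{2-[(2R)-3,3-dimethyloxiran-2-yl]ethyl}-2,4-dimethyl-3-oxocyclohex-4-en-1-yl acetate + 10 its (1S,2R)-ring diastereomer with the same (2R)-oxirane (1:1 mixture carried on together)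
Conditions: D-fructose-derived Shi ketone (0.3 equiv), KHSO5 (as 2KHSO5·KHSO4·K2SO4), K2CO3, Bu4NHSO4, MeCN–CH2(OMe)2–aq. Na2B4O7/Na2EDTA, 0 °C
Reagents that add atoms: potassium peroxymonosulfate [K+].[O-]S(=O)(=O)OO
Why: Shi asymmetric epoxidation uses a chiral dioxirane that oxidises only the electron-rich trisubstituted alkene and, being reagent-controlled, gives the R epoxide in both enantiomers of 8, which turns the racemate into two diastereomers.

**Step 6**
Reactants: 9 and 10 (mixture from step 5)
Product: 11 (5R,6S)-6-{2-[(2R)-3,3-dimethyloxiran-2-yl]ethyl}-5-hydroxy-2,6-dimethylcyclohex-2-en-1-one (10 is recovered unchanged and separated by chromatography)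
Conditions: immobilised Candida antarctica lipase B, pH 7 phosphate buffer–MTBE, 30 °C, to 50% conversion
Reagents that add atoms: none
Why: In this lipase-catalysed kinetic resolution by ester hydrolysis, the empirical large/medium rule for secondary alcohols predicts fast cleavage of the 1R acetate 9 only, which fixes the absolute configuration of C6/C7 (in 11) and of C10′ (in 10).

**Step 7**
Reactants: 11 hydroxy epoxide
Product: 12 (3R,5aS,9aR)-2,2,5a,7-tetramethyl-3-(triisopropylsilyloxy)-3,4,5,5a,9,9a-hexahydro-1-benzoxepin-6(2H)-one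
Conditions: TIPSOTf (1.2 equiv), 2,6-lutidine, MeNO2, −25 → 0 °C
Reagents that add atoms: triisopropylsilyl triflate CC(C)[Si](C(C)C)(C(C)C)OS(=O)(=O)C(F)(F)F
Why: In this silyl-triflate-promoted endo-selective epoxide opening, O7 attacks the tertiary, cation-stabilising epoxide carbon C2 (7-endo), the ring is trans-fused because O7 and C5 are already trans, and silyl transfer leaves C3–O protected.

**Step 8**
Reactants: 12 oxepane enone
Product: 13 (3R,5aS,7S,9aR)-2,2,5a,7-tetramethyl-3-(triisopropylsilyloxy)octahydro-1-benzoxepin-6(2H)-one (C10 methyl axial and cis to the C6 methyl)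
Conditions: H2 (1 atm), Pd/C, EtOAc, rt
Reagents that add atoms: none
Why: Heterogeneous catalytic hydrogenation delivers hydrogen to the face opposite the axial angular methyl at C6, which pushes C10–CH3 onto the methyl face and gives the kinetic axial epimer required by the target.

**Step 9**
Reactants: 13 ketone
Product: 14 (3R,5aR,7S,9aR)-2,2,5a,7-tetramethyl-6-methylidene-3-(triisopropylsilyloxy)decahydro-1-benzoxepine
Conditions: Cp2TiMe2 (3 equiv), toluene–THF, 70 °C, dark
Reagents that add atoms: dimethyltitanocene C[Ti](C)(C1C=CC=C1)C1C=CC=C1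
Why: Petasis methylenation through Cp2Ti=CH2 is non-basic, so it converts the hindered and epimerisable ketone into the exocyclic alkene (C12) without touching C10.

**Step 10**
Reactants: 14 exocyclic alkene
Product: 15 (3R,5aR,6S,7S,9aR)-6-(2-chloroethyl)-2,2,5a,7-tetramethyl-3-(triisopropylsilyloxy)decahydro-1-benzoxepine
Conditions: ICH2Cl (5 equiv), (Me3Si)3SiH (slow addition), Et3B/air, PhH, rt
Reagents that add atoms: chloroiodomethane ClCI
Why: Proposed new method: the silyl radical abstracts iodine from ICH2Cl, the mildly electrophilic chloromethyl radical adds to the open CH2 terminus of the electron-rich 1,1-disubstituted alkene (C12–C12′ bond), and the tertiary C11 radical takes hydrogen from (Me3Si)3SiH on the face away from the two axial methyl groups at C6 and C10, which leaves the side chain equatorial as in the target while the primary C–Cl bond is inert to the chain; the closest known reaction types are Kharasch atom-transfer additions of polyhalomethanes and silane-mediated reductive (Giese-type) radical additions.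

**Step 11**
Reactants: 10 left-series epoxy enone acetate
Product: 16 (6R)-6-{2-[(2R)-3,3-dimethyloxiran-2-yl]ethyl}-2,6-dimethylcyclohexa-2,4-dien-1-one
Conditions: DBU, CH2Cl2, 0 °C → rt; used promptly
Reagents that add atoms: none
Why: In this vinylogous E1cB elimination, gamma-deprotonation of the enone expels the acetate and gives the linearly conjugated dienone, whose 2-methyl and 6,6-dialkyl substitution slows Diels–Alder dimerisation.

**Step 12 (key step)**
Reactants: 16 epoxy dienone
Product: 18 (4aS,6R,8aR)-6-hydroxy-2,5,5,8a-tetramethyl-4a,5,6,7,8,8a-hexahydronaphthalen-1(2H)-one (cis-fused; C2 epimers), via bis-titanium dienolate alkoxide 17 (not isolated)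
Conditions: Cp2TiCl2 (2.5 equiv), Mn dust, THF, rt, slow addition of 16 (0.01 M); cold aq. NaH2PO4
Reagents that add atoms: none
Why: Proposed new method: Cp2TiCl (trivalent titanium, made in the flask) cleaves the epoxide C–O bond at the more substituted carbon, the nucleophilic tertiary C4′ radical closes ring A by 6-exo attack on C5′ (the unhindered electrophilic delta-terminus of the dienone), a second Cp2TiCl reduces the delocalised radical to a titanium dienolate, and cold protonation at the alpha-carbon gives the beta,gamma-enone; C10′ is untouched, the new centres C3′, C5′ and C8′ are all erased later, and the closest known reaction types are the Nugent–RajanBabu epoxide-opening radical cyclisation onto enones and intramolecular Giese 1,6-additions.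

**Step 13**
Reactants: 18 beta,gamma-enone
Product: 20 (4aS,6R,8aR)-4,6-dihydroxy-2,5,5,8a-tetramethyl-4a,5,6,7,8,8a-hexahydronaphthalen-1(4H)-one (C4 carbinol configuration inconsequential), via epoxy ketone 19 (not isolated)
Conditions: mCPBA, NaHCO3, CH2Cl2, 0 °C; then DBU, rt
Reagents that add atoms: 3-chloroperoxybenzoic acid OOC(=O)c1cccc(Cl)c1
Why: Prilezhaev epoxidation of the only alkene is followed by base-induced isomerisation of the beta,gamma-epoxy ketone to the gamma-hydroxy enone (E1cB), which places oxygen on C6′ regiospecifically.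

**Step 14**
Reactants: 15 right-half chloride; 20 left-half hydroxy enone
Product: 23 coupled tertiary allylic alcohol (C9′ carbinol bearing the C12′H2–C12H2 tether; C3′ and C6′ hydroxyls free; C3 still TIPS-protected), via Grignard reagent 21 (not isolated), via dilithium dialkoxide 22 (not isolated)
Conditions: 15, Mg, BrCH2CH2Br (cat.), THF, reflux; 20, LiN(SiMe3)2 (2.1 equiv), THF, −78 °C; LaCl3·2LiCl; combine, −78 → 0 °C; H2O
Reagents that add atoms: none
Why: Lanthanide-promoted Grignard 1,2-addition to the enone carbonyl is the only addition pathway, because both hydroxyls are masked beforehand as alkoxides with a cheap base and LaCl3·2LiCl suppresses enolisation and conjugate addition at the hindered ketone; the new carbinol centre is erased in step 16.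

**Step 15**
Reactants: 23 silyl ether
Product: 24 tetraol (C3, C3′, C6′ secondary and C9′ tertiary hydroxyls)
Conditions: Bu4NF, THF, 50 °C
Reagents that add atoms: none
Why: Fluoride-induced desilylation is driven by the strong Si–F bond and touches no other group.

**Step 16**
Reactants: 24 tetraol
Product: 25 transposed tetraol (C8′=C9′ tetrasubstituted alkene; vicinal C6′/C7′ diol; C3 and C3′ hydroxyls)
Conditions: Re2O7 (5 mol%), Et2O–THF, 0 °C
Reagents that add atoms: none
Why: The rhenium-oxo-catalysed 1,3-transposition of allylic alcohols ([3,3] shift of the perrhenate ester) runs towards the tetrasubstituted alkene and the less crowded secondary alcohol, moving oxygen from C9′ to C7′.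

**Step 17**
Reactants: 25 tetraol
Product: 27 target CNP0302807.1, via tetraketone tautomer 26 (not isolated)
Conditions: IBX (10 equiv), DMSO, rt; silica gel
Reagents that add atoms: none
Why: IBX oxidises all four secondary alcohols and converts the 1,2-diol into the alpha-diketone without C–C cleavage, and enolisation towards C5′ then gives the conjugated diosphenol, which removes the last auxiliary centres and leaves C6, C7, C10, C11 and C10′ as set.

**Compound list**
1 | 2-methylcyclohex-2-en-1-one | CC1=CCCCC1=O | starting material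
2 | (±)-2,6-dimethylcyclohex-2-en-1-one | CC1CCC=C(C)C1=O | intermediate
3 | (±)-(1R*,6R*)-1,3-dimethyl-7-oxabicyclo[4.1.0]heptan-2-one (racemate, one enantiomer drawn) | O=C1C(C)CC[C@H]2O[C@@]12C | intermediate
4 | 5-iodo-2-methylpent-2-ene | CC(C)=CCCI | starting material
5 | dilithium oxido enolate (racemate) | CC1CC[C@@H](O[Li])C(C)=C1O[Li] | intermediate
6 | lithium alkoxide of the alkylated ketone (racemate) | O=C1C(C)CC[C@@H](O[Li])[C@]1(C)CCC=C(C)C | intermediate
7 | (±)-(1R*,2S*)-2,4-dimethyl-2-(4-methylpent-3-en-1-yl)-3-oxocyclohexyl acetate | O=C1C(C)CC[C@@H](OC(C)=O)[C@]1(C)CCC=C(C)C | intermediate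
8 | (±)-(1R*,2S*)-2,4-dimethyl-2-(4-methylpent-3-en-1-yl)-3-oxocyclohex-4-en-1-yl acetate | O=C1C(C)=CC[C@@H](OC(C)=O)[C@]1(C)CCC=C(C)C | intermediate
9 | (1R,2S)-2-{2-[(2R)-3,3-dimethyloxiran-2-yl]ethyl}-2,4-dimethyl-3-oxocyclohex-4-en-1-yl acetate | O=C1C(C)=CC[C@@H](OC(C)=O)[C@]1(C)CC[C@H]2OC2(C)C | intermediate
10 | (1S,2R)-2-{2-[(2R)-3,3-dimethyloxiran-2-yl]ethyl}-2,4-dimethyl-3-oxocyclohex-4-en-1-yl acetate | O=C1C(C)=CC[C@H](OC(C)=O)[C@@]1(C)CC[C@H]2OC2(C)C | intermediate
11 | (5R,6S)-6-{2-[(2R)-3,3-dimethyloxiran-2-yl]ethyl}-5-hydroxy-2,6-dimethylcyclohex-2-en-1-one | O=C1C(C)=CC[C@@H](O)[C@]1(C)CC[C@H]2OC2(C)C | intermediate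
12 | (3R,5aS,9aR)-2,2,5a,7-tetramethyl-3-(triisopropylsilyloxy)-3,4,5,5a,9,9a-hexahydro-1-benzoxepin-6(2H)-one | O=C1C(C)=CC[C@H]2OC(C)(C)[C@H](O[Si](C(C)C)(C(C)C)C(C)C)CC[C@@]21C | intermediate
13 | (3R,5aS,7S,9aR)-2,2,5a,7-tetramethyl-3-(triisopropylsilyloxy)octahydro-1-benzoxepin-6(2H)-one | O=C1[C@@H](C)CC[C@H]2OC(C)(C)[C@H](O[Si](C(C)C)(C(C)C)C(C)C)CC[C@@]21C | intermediate
14 | (3R,5aR,7S,9aR)-2,2,5a,7-tetramethyl-6-methylidene-3-(triisopropylsilyloxy)decahydro-1-benzoxepine | C=C1[C@@H](C)CC[C@H]2OC(C)(C)[C@H](O[Si](C(C)C)(C(C)C)C(C)C)CC[C@@]21C | intermediate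
15 | (3R,5aR,6S,7S,9aR)-6-(2-chloroethyl)-2,2,5a,7-tetramethyl-3-(triisopropylsilyloxy)decahydro-1-benzoxepine | ClCC[C@H]1[C@@H](C)CC[C@H]2OC(C)(C)[C@H](O[Si](C(C)C)(C(C)C)C(C)C)CC[C@@]21C | intermediate
16 | (6R)-6-{2-[(2R)-3,3-dimethyloxiran-2-yl]ethyl}-2,6-dimethylcyclohexa-2,4-dien-1-one | O=C1C(C)=CC=C[C@@]1(C)CC[C@H]2OC2(C)C | intermediate
17 | bis(chlorotitanocene) dienolate alkoxide | Cl[Ti](C1C=CC=C1)(C1C=CC=C1)OC1=C(C)C=C[C@H]2C(C)(C)[C@H](O[Ti](Cl)(C3C=CC=C3)C3C=CC=C3)CC[C@@]12C | intermediate
18 | (4aS,6R,8aR)-6-hydroxy-2,5,5,8a-tetramethyl-4a,5,6,7,8,8a-hexahydronaphthalen-1(2H)-one | O=C1C(C)C=C[C@H]2C(C)(C)[C@H](O)CC[C@@]12C | intermediate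
19 | 3,4-epoxide of 18 | O=C1C(C)C2OC2[C@H]3C(C)(C)[C@H](O)CC[C@@]13C | intermediate
20 | (4aS,6R,8aR)-4,6-dihydroxy-2,5,5,8a-tetramethyl-4a,5,6,7,8,8a-hexahydronaphthalen-1(4H)-one | O=C1C(C)=CC(O)[C@H]2C(C)(C)[C@H](O)CC[C@@]12C | intermediate
21 | Grignard reagent from 15 | Cl[Mg]CC[C@H]1[C@@H](C)CC[C@H]2OC(C)(C)[C@H](O[Si](C(C)C)(C(C)C)C(C)C)CC[C@@]21C | intermediate
22 | dilithium dialkoxide of 20 | O=C1C(C)=CC(O[Li])[C@H]2C(C)(C)[C@H](O[Li])CC[C@@]12C | intermediate
23 | coupled tertiary allylic alcohol, C3 TIPS ether | CC1=CC(O)[C@H]2C(C)(C)[C@H](O)CC[C@@]2(C)C1(O)CC[C@H]3[C@@H](C)CC[C@H]4OC(C)(C)[C@H](O[Si](C(C)C)(C(C)C)C(C)C)CC[C@@]43C | intermediate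
24 | tetraol (C9′ tertiary carbinol) | CC1=CC(O)[C@H]2C(C)(C)[C@H](O)CC[C@@]2(C)C1(O)CC[C@H]3[C@@H](C)CC[C@H]4OC(C)(C)[C@H](O)CC[C@@]43C | intermediate
25 | transposed tetraol (C6′/C7′ diol, C8′=C9′) | CC1=C(CC[C@H]2[C@@H](C)CC[C@H]3OC(C)(C)[C@H](O)CC[C@@]32C)[C@]4(C)CC[C@@H](O)C(C)(C)[C@@H]4C(O)C1O | intermediate
26 | tetraketone (6′,7′-dione tautomer) | CC1=C(CC[C@H]2[C@@H](C)CC[C@H]3OC(C)(C)C(=O)CC[C@@]32C)[C@]4(C)CCC(=O)C(C)(C)[C@@H]4C(=O)C1=O | intermediate
27 | CNP0302807.1 | CC1=C(CC[C@H]2[C@@H](C)CC[C@H]3OC(C)(C)C(=O)CC[C@@]32C)[C@]2(C)CCC(=O)C(C)(C)C2=C(O)C1=O | target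

**Step count**
- Total step count: 17.
- Longest linear sequence: 14 (steps 1–10 and 14–17).

**The three steps most likely to fail**

Step 7. The 7-endo opening competes with 6-exo opening and with participation of the carbonyl oxygen. The fallback sets out from 11 and returns at 12. The epoxide is isomerised with Al(OiPr)3 (toluene, 80 °C) to the allylic alcohol (5R,6S)-5-hydroxy-6-[(3R)-3-hydroxy-4-methylpent-4-en-1-yl]-2,6-dimethylcyclohex-2-en-1-one F1. The less hindered allylic hydroxyl is silylated (TIPSCl, imidazole) to the mono-TIPS ether F2. The tertiary ether is then closed by cobalt-hydride hydrogen-atom transfer with radical-polar crossover (hydroalkoxylation). The reagents are the cobalt salen complex Co(C36H52N2O2), N-fluoro-2,4,6-trimethylpyridinium triflate and (Me2SiH)2O. In this approach only C2 can become the cationic site, so the regiochemistry question disappears.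

Step 10. The intermolecular addition of the chloromethyl radical to a flanked alkene may be too slow. The fallback sets out from 14 and returns at 15. RhCl(PPh3)3-catalysed hydroboration with pinacolborane from the same open face gives the primary boronate F3, with C11 set by syn addition. Matteson homologation with LiCH2Cl gives the homologous boronate F4. NaBO3 oxidation gives the primary alcohol F5, and Appel chlorination (PPh3, CCl4) gives 15.

Step 12. Low-valent titanium may reduce the dienone, or may deoxygenate the epoxide before cyclisation. The fallback sets out from 16 and returns at 18. The epoxide is isomerised with Al(OiPr)3 to the allylic alcohol (6R)-6-[(3R)-3-hydroxy-4-methylpent-4-en-1-yl]-2,6-dimethylcyclohexa-2,4-dien-1-one F6. The same tertiary C4′ radical is then generated by iron-hydride hydrogen-atom transfer to the 1,1-disubstituted alkene (Fe(acac)3 cat., PhSiH3, EtOH, 60 °C). It closes ring A reductively without any stoichiometric reducing metal.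

**Further compounds**
F1 | step 7 | (5R,6S)-5-hydroxy-6-[(3R)-3-hydroxy-4-methylpent-4-en-1-yl]-2,6-dimethylcyclohex-2-en-1-one | O=C1C(C)=CC[C@@H](O)[C@]1(C)CC[C@@H](O)C(C)=C
F2 | step 7 | mono-TIPS ether of F1 at the allylic hydroxyl | O=C1C(C)=CC[C@@H](O)[C@]1(C)CC[C@@H](O[Si](C(C)C)(C(C)C)C(C)C)C(C)=C
F3 | step 10 | C12 pinacol boronate | CC1(C)OB(OC1(C)C)C[C@H]2[C@@H](C)CC[C@H]3OC(C)(C)[C@H](O[Si](C(C)C)(C(C)C)C(C)C)CC[C@@]32C
F4 | step 10 | C12′ pinacol boronate | CC1(C)OB(OC1(C)C)CC[C@H]2[C@@H](C)CC[C@H]3OC(C)(C)[C@H](O[Si](C(C)C)(C(C)C)C(C)C)CC[C@@]32C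
F5 | step 10 | C12′ primary alcohol | OCC[C@H]2[C@@H](C)CC[C@H]3OC(C)(C)[C@H](O[Si](C(C)C)(C(C)C)C(C)C)CC[C@@]32C
F6 | step 12 | (6R)-6-[(3R)-3-hydroxy-4-methylpent-4-en-1-yl]-2,6-dimethylcyclohexa-2,4-dien-1-one | O=C1C(C)=CC=C[C@@]1(C)CC[C@@H](O)C(C)=C
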